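**Retrosynthetic overview**

1. Numbering: ring A has C1 (biaryl carbon), C2 (OH), C4 (OMe) and C6 (CH2CH2 to ring C); ring B has C1' bonded to C1, OH at C2' and C5', and H at C3', C4', C6'. The strategy rests on ring B: a para-dioxygenated benzene whose only carbon substituent, the C1–C1' bond, sits beside the C2' oxygen. This is the native substitution pattern of a Dötz benzannulation.
2. Target 19 ⇐ arylbenzoquinone 17 (H2, Pd/C reduces the quinone and removes both benzyl groups) ⇐ ring B 4-methoxyphenol trimethylsilyl ether 15 (oxidative demethylation).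
3. Ring B of 15 is cut at C5'–C6', C1'–C2' and C2'–C3' into terminal aryl alkyne 9 (C1', C6'), one CO ligand (C2') and the β-silylvinyl methoxycarbene complex 14 of zerovalent chromium (C3', C4', C5').
4. Alkyne 9 ⇐ aldehyde 8 ⇐ ester 6 ⇐ lateral alkylation of toluate 3 (from methyl orsellinate 1) with benzylic bromide 4; complex 14 ⇐ vinyl bromide 10 + Cr(CO)6 11.
5. Ring order: rings A and C are purchased; ring B is the only ring formed, in step 8.

Key step: step 8

Remark: the target SMILES carries no stereodescriptor, so the tri-ortho-substituted biaryl axis is treated as configurationally undefined and the route needs no stereocontrol.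

**Route**

Step 1
Reactants: 1 methyl orsellinate (methyl 2,4-dihydroxy-6-methylbenzoate)
Product: 2 methyl 2-hydroxy-4-methoxy-6-methylbenzoate
Conditions: MeI (1.05 equiv), K2CO3, acetone, rt
Reagents that add atoms: iodomethane, CI
Why: Williamson O-methylation should occur at the free 4-OH, because the 2-OH is hydrogen-bonded to the ester carbonyl and is much less nucleophilic.

Step 2
Reactants: 2 methyl 2-hydroxy-4-methoxy-6-methylbenzoate
Product: 3 methyl 2-(benzyloxy)-4-methoxy-6-methylbenzoate
Conditions: BnBr, K2CO3, DMF, 60 °C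
Reagents that add atoms: benzyl bromide, BrCc1ccccc1
Why: Williamson benzylation of the remaining chelated phenol under more forcing conditions installs a group that is removed by the final hydrogenation and that prevents an ortho-alkynylphenol from cyclizing to a benzofuran later.

Step 3
Reactants: 3 methyl 2-(benzyloxy)-4-methoxy-6-methylbenzoate; 4 3-(benzyloxy)benzyl bromide
Product: 6 methyl 2-(benzyloxy)-6-[2-(3-(benzyloxy)phenyl)ethyl]-4-methoxybenzoate, via lateral lithio toluate 5 (not isolated)
Conditions: LiN(i-Pr)2 (1.2 equiv), THF, −78 °C, 30 min; then 4, −78 → −40 °C; aq. NH4Cl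
Reagents that add atoms: none
Why: Lateral lithiation of the ortho-toluate gives an ester-stabilized benzylic anion that should be C-alkylated by the reactive benzylic bromide (SN2) at low temperature, while the much less acidic benzyl ether CH2 groups are left alone.

Step 4
Reactants: 6 methyl 2-(benzyloxy)-6-[2-(3-(benzyloxy)phenyl)ethyl]-4-methoxybenzoate
Product: 7 [2-(benzyloxy)-6-[2-(3-(benzyloxy)phenyl)ethyl]-4-methoxyphenyl]methanol
Conditions: LiAlH4, THF, 0 → 50 °C; NaOH/H2O work-up
Reagents that add atoms: none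
Why: LiAlH4 reduction of the hindered, electron-rich benzoate should give the benzylic alcohol, with aryl and benzyl ethers inert.

Step 5
Reactants: 7 [2-(benzyloxy)-6-[2-(3-(benzyloxy)phenyl)ethyl]-4-methoxyphenyl]methanol
Product: 8 2-(benzyloxy)-6-[2-(3-(benzyloxy)phenyl)ethyl]-4-methoxybenzaldehyde
Conditions: activated MnO2 (excess), CH2Cl2, rt
Reagents that add atoms: none
Why: MnO2 oxidation of the activated benzylic alcohol should stop at the aldehyde under neutral conditions, avoiding the acid that an electron-rich benzylic alcohol would not tolerate.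

Step 6
Reactants: 8 2-(benzyloxy)-6-[2-(3-(benzyloxy)phenyl)ethyl]-4-methoxybenzaldehyde
Product: 9 1-(benzyloxy)-2-ethynyl-5-methoxy-3-[2-(3-(benzyloxy)phenyl)ethyl]benzene
Conditions: dimethyl (1-diazo-2-oxopropyl)phosphonate (1.5 equiv), K2CO3, MeOH/THF, rt
Reagents that add atoms: dimethyl (1-diazo-2-oxopropyl)phosphonate, COP(=O)(OC)C(=[N+]=[N-])C(C)=O
Why: In the Ohira–Bestmann variant of the Seyferth–Gilbert homologation, methanolysis releases the diazomethylphosphonate anion, which olefinates the aldehyde to a diazoalkene that loses N2 and undergoes a 1,2-hydrogen shift to the terminal alkyne under conditions mild enough for the benzyl ethers.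

Step 7
Reactants: 10 (E)-(2-bromovinyl)trimethylsilane; 11 hexacarbonylchromium Cr(CO)6
Product: 14 pentacarbonyl[(E)-1-methoxy-3-(trimethylsilyl)prop-2-enylidene]chromium, via (E)-2-(trimethylsilyl)vinyllithium 12 (not isolated), via lithium acylchromate 13 (not isolated)
Conditions: t-BuLi (2.0 equiv), Et2O, −78 °C; then Cr(CO)6, Et2O/THF, 0 °C → rt; evaporate; Me3OBF4, CH2Cl2, 0 °C → rt
Reagents that add atoms: trimethyloxonium tetrafluoroborate, C[O+](C)C.F[B-](F)(F)F
Why: In this Fischer carbene synthesis, bromine–lithium exchange proceeds with retention of the E geometry, the vinyllithium adds to a CO ligand to give the acyl chromate, and the hard oxonium salt methylates it on oxygen; the β-silyl group makes the otherwise polymerization-prone vinylcarbene complex handleable.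

Step 8
Reactants: 9 1-(benzyloxy)-2-ethynyl-5-methoxy-3-[2-(3-(benzyloxy)phenyl)ethyl]benzene; 14 pentacarbonyl[(E)-1-methoxy-3-(trimethylsilyl)prop-2-enylidene]chromium (1.5 equiv)
Product: 15 2-(benzyloxy)-6-[2-(3-(benzyloxy)phenyl)ethyl]-4,5'-dimethoxy-2'-(trimethylsilyloxy)-1,1'-biphenyl
Conditions: THF (0.05 M), 55 °C, Ar; then air, rt; filtration through Et3N-deactivated silica
Reagents that add atoms: none
Why: Thermal loss of one CO from 14 lets alkyne 9 coordinate and insert into the chromium–carbon double bond (bond C5'–C6'), and CO insertion at the new carbene carbon then gives a chromium-bound dienylketene (bond C1'–C2'). Ring B closes by a six-electron electrocyclization of this ketene (bond C2'–C3') to a cyclohexa-2,4-dienone whose sp3 carbon C3' carries H and SiMe3, and a 1,3-shift of silicon from carbon to oxygen aromatizes it to the aryl trimethylsilyl ether. The closest known reaction type is the Dötz benzannulation of alkenyl Fischer carbene complexes with terminal aryl alkynes, in which β-silylvinyl complexes serve as stable equivalents of the parent vinyl complex. No stereocenter is formed, and the biaryl bond is already present as the aryl–alkyne bond, so no hindered biaryl coupling is required. The step needs the aryl-bearing alkyne carbon to end up next to the CO-derived carbon, which the steric difference between H and the 2,6-disubstituted aryl group of a terminal alkyne should secure; the reverse orientation would converge on the same quinone in step 9 because ring B carries no other substituent. Phenol formation over cyclobutenone or furan by-products is favoured by the alkenyl complex in THF, and the brief air exposure destroys the spent chromium carbonyl fragment before filtration.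

Step 9
Reactants: 15 2-(benzyloxy)-6-[2-(3-(benzyloxy)phenyl)ethyl]-4,5'-dimethoxy-2'-(trimethylsilyloxy)-1,1'-biphenyl
Product: 17 2-[2-(benzyloxy)-6-[2-(3-(benzyloxy)phenyl)ethyl]-4-methoxyphenyl]-1,4-benzoquinone, via free 4-methoxyphenol 16 (not isolated)
Conditions: (NH4)2Ce(NO3)6 (2.5 equiv), MeCN/H2O 4:1, 0 °C, 20 min
Reagents that add atoms: water, O
Why: The acidic aqueous oxidant should hydrolyse the labile aryl trimethylsilyl ether and oxidize the resulting 4-methoxyphenol in two one-electron steps, with water adding at C5' and methanol leaving (oxidative demethylation) to give the p-benzoquinone, while ring A, which lacks a para-dioxygen pattern, and the benzyl ethers resist the oxidant at 0 °C.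

Step 10
Reactants: 17 2-[2-(benzyloxy)-6-[2-(3-(benzyloxy)phenyl)ethyl]-4-methoxyphenyl]-1,4-benzoquinone
Product: 19 2-[2-hydroxy-6-[2-(3-hydroxyphenyl)ethyl]-4-methoxyphenyl]benzene-1,4-diol, via hydroquinone dibenzyl ether 18 (not isolated)
Conditions: H2 (1 atm), 10% Pd/C, EtOAc/MeOH, rt; filtration and concentration under Ar
Reagents that add atoms: none
Why: Catalytic hydrogenation should first reduce the quinone to the hydroquinone and then hydrogenolyse both benzyl aryl ethers, leaving the ring A methyl ether and the arenes untouched.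

**Compound list**

1 | methyl orsellinate (methyl 2,4-dihydroxy-6-methylbenzoate) | COC(=O)c1c(C)cc(O)cc1O | starting material
2 | methyl 2-hydroxy-4-methoxy-6-methylbenzoate | COC(=O)c1c(C)cc(OC)cc1O | intermediate
3 | methyl 2-(benzyloxy)-4-methoxy-6-methylbenzoate | COC(=O)c1c(C)cc(OC)cc1OCc1ccccc1 | intermediate
4 | 3-(benzyloxy)benzyl bromide | BrCc1cccc(OCc2ccccc2)c1 | starting material
5 | lateral lithio toluate, methyl 2-(benzyloxy)-6-(lithiomethyl)-4-methoxybenzoate | [Li]Cc1cc(OC)cc(OCc2ccccc2)c1C(=O)OC | intermediate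
6 | methyl 2-(benzyloxy)-6-[2-(3-(benzyloxy)phenyl)ethyl]-4-methoxybenzoate | COC(=O)c1c(CCc2cccc(OCc3ccccc3)c2)cc(OC)cc1OCc1ccccc1 | intermediate
7 | [2-(benzyloxy)-6-[2-(3-(benzyloxy)phenyl)ethyl]-4-methoxyphenyl]methanol | OCc1c(CCc2cccc(OCc3ccccc3)c2)cc(OC)cc1OCc1ccccc1 | intermediate
8 | 2-(benzyloxy)-6-[2-(3-(benzyloxy)phenyl)ethyl]-4-methoxybenzaldehyde | O=Cc1c(CCc2cccc(OCc3ccccc3)c2)cc(OC)cc1OCc1ccccc1 | intermediate
9 | 1-(benzyloxy)-2-ethynyl-5-methoxy-3-[2-(3-(benzyloxy)phenyl)ethyl]benzene | C#Cc1c(OCc2ccccc2)cc(OC)cc1CCc1cccc(OCc2ccccc2)c1 | intermediate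
10 | (E)-(2-bromovinyl)trimethylsilane | C[Si](C)(C)/C=C/Br | starting material
11 | hexacarbonylchromium Cr(CO)6 | O=C=[Cr](=C=O)(=C=O)(=C=O)(=C=O)=C=O | starting material
12 | (E)-2-(trimethylsilyl)vinyllithium | [Li]/C=C/[Si](C)(C)C | intermediate
13 | lithium pentacarbonyl[(E)-3-(trimethylsilyl)acryloyl]chromate | [Li+].[O-]C(/C=C/[Si](C)(C)C)=[Cr](=C=O)(=C=O)(=C=O)(=C=O)=C=O | intermediate
14 | pentacarbonyl[(E)-1-methoxy-3-(trimethylsilyl)prop-2-enylidene]chromium | COC(/C=C/[Si](C)(C)C)=[Cr](=C=O)(=C=O)(=C=O)(=C=O)=C=O | intermediate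
15 | 2-(benzyloxy)-6-[2-(3-(benzyloxy)phenyl)ethyl]-4,5'-dimethoxy-2'-(trimethylsilyloxy)-1,1'-biphenyl | COc1ccc(O[Si](C)(C)C)c(-c2c(OCc3ccccc3)cc(OC)cc2CCc2cccc(OCc3ccccc3)c2)c1 | intermediate
16 | 2-(benzyloxy)-6-[2-(3-(benzyloxy)phenyl)ethyl]-4,5'-dimethoxy-1,1'-biphenyl-2'-ol | COc1ccc(O)c(-c2c(OCc3ccccc3)cc(OC)cc2CCc2cccc(OCc3ccccc3)c2)c1 | intermediate
17 | 2-[2-(benzyloxy)-6-[2-(3-(benzyloxy)phenyl)ethyl]-4-methoxyphenyl]-1,4-benzoquinone | O=C1C=CC(=O)C(-c2c(OCc3ccccc3)cc(OC)cc2CCc2cccc(OCc3ccccc3)c2)=C1 | intermediate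
18 | 2-[2-(benzyloxy)-6-[2-(3-(benzyloxy)phenyl)ethyl]-4-methoxyphenyl]benzene-1,4-diol | Oc1ccc(O)c(-c2c(OCc3ccccc3)cc(OC)cc2CCc2cccc(OCc3ccccc3)c2)c1 | intermediate
19 | 2-[2-hydroxy-6-[2-(3-hydroxyphenyl)ethyl]-4-methoxyphenyl]benzene-1,4-diol (CNP0121738.0) | COc1cc(O)c(-c2cc(O)ccc2O)c(CCc2cccc(O)c2)c1 | target

**Step count**

Total: 10 steps. Longest linear sequence: 9 steps (steps 1–6 and 8–10 from methyl orsellinate 1); step 7 is a one-step branch.

**Steps most likely to fail**

Step 8. The hindered 2,6-disubstituted aryl alkyne may insert slowly, so that alkyne oligomerization, cyclobutenone or furan formation, or hydrogen rather than silicon migration in the dienone competes with clean benzannulation. The fallback sets out from aldehyde 8 and replaces the annulation by a cross-coupling. Dakin oxidation (m-CPBA, CH2Cl2, 0 °C → rt) should give 2-(benzyloxy)-6-[2-(3-(benzyloxy)phenyl)ethyl]-4-methoxyphenyl formate F1. This is methanolysed in the same flask (K2CO3, MeOH) to 2-(benzyloxy)-6-[2-(3-(benzyloxy)phenyl)ethyl]-4-methoxyphenol F2. Tf2O and pyridine (CH2Cl2, 0 °C) convert it into the aryl trifluoromethanesulfonate F3. Suzuki–Miyaura coupling with commercial (2,5-dimethoxyphenyl)boronic acid (Pd(OAc)2, SPhos, K3PO4, toluene/H2O, 100 °C) should give 2-(benzyloxy)-6-[2-(3-(benzyloxy)phenyl)ethyl]-2',4,5'-trimethoxy-1,1'-biphenyl F4. Oxidative demethylation of its hydroquinone dimethyl ether ring with (NH4)2Ce(NO3)6 in MeCN/H2O comes back to the route at quinone 17.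

Step 3. The lithiated methyl toluate may undergo Claisen-type self-condensation with unreacted ester, and proton transfer from the product may lead to double alkylation. The fallback sets out from ester 3. Saponification (KOH, DMSO/H2O, 80 °C; cold acidification) gives 2-(benzyloxy)-4-methoxy-6-methylbenzoic acid F5. With LiN(i-Pr)2 (2.2 equiv, THF, −78 → 0 °C) this forms the dilithio carboxylate–benzylic dianion F6, which cannot self-condense. Alkylation with bromide 4 gives 2-(benzyloxy)-6-[2-(3-(benzyloxy)phenyl)ethyl]-4-methoxybenzoic acid F7. Reduction with LiAlH4 (THF, reflux) comes back to the route at alcohol 7.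

Step 6. Addition of the diazophosphonate anion to the di-ortho-substituted, electron-rich aldehyde may be slower than decomposition of the reagent, leaving the carbonyl unconverted. The fallback sets out from aldehyde 8 and uses the Corey–Fuchs sequence. CBr4 and PPh3 (CH2Cl2, 0 °C) should give 1-(benzyloxy)-2-(2,2-dibromovinyl)-5-methoxy-3-[2-(3-(benzyloxy)phenyl)ethyl]benzene F8. n-BuLi (2.1 equiv, THF, −78 °C) induces bromine–lithium exchange and Fritsch–Buttenberg–Wiechell rearrangement to the lithium acetylide F9. Quenching with aqueous NH4Cl comes back to the route at alkyne 9.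

**Further compounds**

F1 | step 8 | 2-(benzyloxy)-6-[2-(3-(benzyloxy)phenyl)ethyl]-4-methoxyphenyl formate | O=COc1c(OCc2ccccc2)cc(OC)cc1CCc1cccc(OCc2ccccc2)c1
F2 | step 8 | 2-(benzyloxy)-6-[2-(3-(benzyloxy)phenyl)ethyl]-4-methoxyphenol | Oc1c(OCc2ccccc2)cc(OC)cc1CCc1cccc(OCc2ccccc2)c1
F3 | step 8 | 2-(benzyloxy)-6-[2-(3-(benzyloxy)phenyl)ethyl]-4-methoxyphenyl trifluoromethanesulfonate | O=S(=O)(Oc1c(OCc2ccccc2)cc(OC)cc1CCc1cccc(OCc2ccccc2)c1)C(F)(F)F
F4 | step 8 | 2-(benzyloxy)-6-[2-(3-(benzyloxy)phenyl)ethyl]-2',4,5'-trimethoxy-1,1'-biphenyl | COc1ccc(OC)c(-c2c(OCc3ccccc3)cc(OC)cc2CCc2cccc(OCc3ccccc3)c2)c1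
F5 | step 3 | 2-(benzyloxy)-4-methoxy-6-methylbenzoic acid | Cc1cc(OC)cc(OCc2ccccc2)c1C(=O)O
F6 | step 3 | lithium 2-(benzyloxy)-6-(lithiomethyl)-4-methoxybenzoate | [Li]Cc1cc(OC)cc(OCc2ccccc2)c1C(=O)O[Li]
F7 | step 3 | 2-(benzyloxy)-6-[2-(3-(benzyloxy)phenyl)ethyl]-4-methoxybenzoic acid | OC(=O)c1c(CCc2cccc(OCc3ccccc3)c2)cc(OC)cc1OCc1ccccc1
F8 | step 6 | 1-(benzyloxy)-2-(2,2-dibromovinyl)-5-methoxy-3-[2-(3-(benzyloxy)phenyl)ethyl]benzene | BrC(Br)=Cc1c(OCc2ccccc2)cc(OC)cc1CCc1cccc(OCc2ccccc2)c1
F9 | step 6 | lithium [2-(benzyloxy)-6-[2-(3-(benzyloxy)phenyl)ethyl]-4-methoxyphenyl]acetylide | [Li]C#Cc1c(OCc2ccccc2)cc(OC)cc1CCc1cccc(OCc2ccccc2)c1
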